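We decide to judge these set-ups by one comparison: of what is forming at a given moment, how much is target, and how does that share drift as the flask ages?

| setting | elm | maple | ash | ochre | grey | teal | green |
|---|---|---|---|---|---|---|---|
| starting material | 0.50 M | 0.50 M | 0.50 M | 0.50 M | 0.50 M | 0.50 M | 0.50 M |
| second substrate | 1 equiv | 1 equiv | 1 equiv | 1.00 equiv | 1.00 equiv (fed, over 1.25 d) | 1.00 equiv | 1.00 equiv |
| free catalyst | 0.13 mol% | 0.18 mol% | 0.29 mol% | 0.13 mol% | 0.13 mol% | 0.13 mol% | 0.13 mol% |
| remark | run made earlier | run made earlier | run made earlier | everything together in a closed stirred flask, run for 2.5 d | a stirred flask in which second substrate is dosed at a steady rate over 1.25 d without added volume, worked up at 2.5 d | a single well-mixed tank run continuously and read at steady state, 2.5 d in it on average | one stirred flow tank at steady state, fed with the mixture as stated, mean residence time 25.0 d |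
| time |  |  |  | 2.5 d | 2.5 d |  |  |

| run | time / d | target / % | uncatalysed product / % | starting material / % |
|---|---|---|---|---|
| elm | 0.167 | 10 | 6 | 62 |
| elm | 0.500 | 21 | 12 | 32 |
| elm | 0.833 | 25 | 13 | 20 |
| elm | 1.25 | 36 | 18 | 16 |
| elm | 2.08 | 46 | 15 | 12 |
| elm | 2.50 | 49 | 24 | 8 |
| maple | 0.208 | 16 | 6 | 50 |
| maple | 0.625 | 32 | 11 | 23 |
| maple | 1.04 | 40 | 12 | 9 |
| maple | 1.67 | 51 | 15 | 7 |
| maple | 2.50 | 61 | 17 | 5 |
| maple | 3.00 | 68 | 18 | 4 |
| ash | 0.500 | 38 | 9 | 20 |
| ash | 1.04 | 54 | 10 | 6 |
| ash | 1.67 | 68 | 12 | 7 |
| ash | 2.08 | 72 | 15 | 1 |
| ash | 2.50 | 76 | 13 | 5 |
| ash | 3.00 | 80 | 11 | 2 |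

(each reading ± 2 percentage points)

- the stated concentrations are those of everything mixed, before any reaction; amounts are the same in each set-up
- the feed brings no volume worth counting
- the earlier runs were made in a closed, stirred flask

- the set-up with the highest share of target in all that became target or uncatalysed product, at the outlet or at the end ("none" if the first two lie within 2 percentage points) (ochre / grey / teal / green / none)
- share of target in all that became target or uncatalysed product, at the outlet or at the end, ochre
- share of target in all that became target or uncatalysed product, at the outlet or at the end, grey
- share of target in all that became target or uncatalysed product, at the outlet or at the end, teal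
- share of target in all that became target or uncatalysed product, at the outlet or at the end, green

The elm run has ochre's charge in a closed flask. At its reading of 0.500 d, target makes up 63.6% of the two products. From there to the mean of its last two readings, target gains 26 percentage points of the charge and uncatalysed product gains 7.5 points. So target takes 77.9% of what forms in that stretch, and we call this the late share, a differential selectivity, which as read stands above the opening figure. The whole mix at elm's last two readings is 70.9% target, and that is our figure for ochre.

Now we turn the question round. For ochre to draw level with green on this reckoning, the late share would have to sink to that mix, so uncatalysed product would have had to gain 11 points in elm instead of 7.5 points. That gap of 3.4 points is under two readings' scatter, so our footing is narrow. Green, at 25.0 d on average against 2.5 d for ochre, should sit at the late stage throughout, so we commit to green near the late share, above ochre, with grey and teal between them.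

The forecast gives 70% for ochre, 69% for grey, 69% for teal and 78% for green, and names green as best: “Green has time to drain the pool, about 78%, so it is best”.

The flasks give 71.1% for ochre, 73.1% for grey, 74.8% for teal and 78.9% for green, so green is best.

    starting material + free catalyst ⇌ catalyst intermediate A (K = 3.70 M⁻¹, k = 0.0400 M⁻¹ s⁻¹)
    catalyst intermediate A → free catalyst + target (k = 0.0170 s⁻¹)
    second substrate + free catalyst ⇌ catalyst intermediate B (K = 4.60 M⁻¹, k = 0.0230 M⁻¹ s⁻¹)
    catalyst intermediate B → free catalyst + second product (k = 0.0170 s⁻¹)
    starting material ⇌ dormant form (K = 1.70, k = 2.20 × 10⁻⁵ s⁻¹)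
    starting material → uncatalysed product (k = 4.10 × 10⁻⁶ s⁻¹)

In green, starting material stands at 2.24% of the charge everywhere in the tank. Ochre ends at 2.5 d with 20.2% uncatalysed product, which at its share means 69.9% of the charge has become the two products. If the rest of the charge follows at the late share of 77.9%, the mix comes to 73.1%, and ochre left to 25.0 d gives 73.3%.

The runs were generated by integration from invented constants; scatter was added.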